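For each electrophile that made target in the east run between 4.00 min and 10.0 min, 0.347 went to side product, and this ratio carries the whole estimate.

| flask | electrophile | free base | protonated nucleophile | remark | time |
|---|---|---|---|---|---|
| east | 20 mM | 60 mM | 36 mM | run made earlier |  |
| north-east | 20 mM | 30 mM | 36 mM | run made earlier |  |
| north-west | 20 mM | 120 mM | 36 mM | run made earlier |  |
| amber | 20 mM (fed, over 30 min) | 60.0 mM | 36.0 mM | all else is in the flask from the start; the feed brings no volume worth counting | 50 min |
| red | 20 mM | 60.0 mM (fed, over 8.0 min) | 36.0 mM | all else is in the flask from the start; the feed brings no volume worth counting | 50 min |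
| teal | 20 mM | 60.0 mM (in portions, 4, over 30 min) | 36.0 mM | first portion at the start, last at 30 min | 50 min |
| blue | 20 mM | 60.0 mM (fed, over 30 min) | 36.0 mM | all else is in the flask from the start; the feed brings no volume worth counting | 50 min |
| violet | 20 mM | 60.0 mM | 36.0 mM | everything together at the start | 50 min |

| run | time / min | side product / % | target / % | electrophile / % |
|---|---|---|---|---|
| east | 4.00 | 10.5 | 37.6 | 52.9 |
| east | 10.0 | 25.8 | 52.0 | 22.2 |
| east | 20.0 | 37.2 | 57.0 | 5.7 |
| east | 30.0 | 40.1 | 58.0 | 1.9 |
| north-east | 4.00 | 8.4 | 28.5 | 63.5 |
| north-east | 10.0 | 24.7 | 37.2 | 38.3 |
| north-east | 20.0 | 42.5 | 38.5 | 19.6 |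
| north-east | 30.0 | 51.3 | 37.7 | 11.7 |
| north-west | 8.00 | 21.2 | 52.7 | 26.6 |
| north-west | 15.0 | 32.1 | 59.1 | 9.0 |
| north-west | 25.0 | 35.7 | 61.5 | 1.8 |
| north-west | 30.0 | 36.8 | 62.4 | 1.2 |

(readings scatter by 0.3 percentage points)

- which flask leads in amount of side product, in percent of the electrophile charged ("all alike" within 1.5 percentage points) (amber / red / teal / blue / violet / all alike)
- how much side product is there at the end, in percent of the electrophile charged: amber
- how much side product is there at the end, in percent of the electrophile charged: red
- how much side product is there at the end, in percent of the electrophile charged: teal
- how much side product is there at the end, in percent of the electrophile charged: blue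
- how much side product is there at the end, in percent of the electrophile charged: violet

- percentages count the electrophile that a species holds: one side product counts as two
- a reading or a percentage of target counts all its forms, free or not

1. Count events, not percentages. One side product holds two electrophiles and consumes one target, so side events are half the rise in side product, and target-making events are the rise in target plus that half. The ratio above is this local selectivity.

2. Assume both steps are first order in electrophile, with the side step also first order in target. The ratio then equals [target] divided by the crossover concentration: the [target] at which electrophile divides equally and target stops growing. East averaged 8.96 mM over that interval, so the crossover is 25.8 mM.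

3. Objection: it depends on the base. The same interval of the north-east run gives a ratio of 0.484 and a crossover of 13.6 mM, lower than east. Its target then tops out near 7.70 mM.

4. With crossover x held fixed and the electrophile spent, let p be final [target]/x and c the charge/x. Integrating gives p = 1 − exp(−(c + p)/2), which has to be iterated.

5. Violet is east continued. Starting from east's last target, one round gives p = 0.458, and further rounds settle at 0.461, so side product is 40.5%. Amber should stay close, since feeding electrophile slows both steps alike.

6. Teal holds 30 mM of base from 10.0 min to 20.0 min, so I take the north-east crossover. Starting at p = 0, the rounds give 0.521, 0.631, 0.651, and further rounds settle at 0.655, so side product is 55.5%.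

7. Objection: blue reaches that base level at 15.0 min, so this estimate cannot separate blue from teal.

8. The forecast names teal: teal 50%, blue 49%, violet 41.6%, amber 41.3%, red 40.8%. Its ground is “Slow or portioned base keeps free nucleophile low while electrophile is high.” My teal stands higher.

9. The flasks end at: teal 53.7%, blue 50.5%, red 42.4%, violet 41.1%, amber 40.1%. Teal leads.

    electrophile + nucleophile → acid set free + target (k = 0.0870 M⁻¹ s⁻¹)
    nucleophile + acid set free ⇌ protonated nucleophile, settled at all times (K = 52000 M⁻¹)
    acid set free + free base ⇌ salt of the base, settled at all times (K = 7.90 × 10⁵ M⁻¹)
    electrophile + target → side product (k = 0.0690 M⁻¹ s⁻¹)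
    crystals ⇌ target, rate k5*(cs5 - [target]) while solid is left; crystals form when [target] > cs5 (solubility = 11.0 mM, k = 0.0130 s⁻¹)
    free base ⇌ dormant form (K = 0.530, k = 0.00190 s⁻¹)

Teal ends 14 percentage points above amber; that gap falls to 3.5 points without the joining of acid set free with free base, and to 4.6 points without the return of dormant form to free base. The north-east crossover puts teal's target at 44.5%, and the flask holds 45.5%. For the neighbour of teal charged with 5.0 mM of electrophile, the east crossover gives p = 0.0923, 0.133, 0.151, 0.158, and further rounds settle at 0.163, so target is 84.1%; that flask holds 82.6%.

The readings are calculated on assumed constants; scatter was added.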